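The numbers in the tables are calculated with made-up constants; scatter was added.

Adding the Q and Z peaks gives the X that has reacted: X becomes Q, and Q becomes Z.

common to all: D 0.5 mol%

|  | X | remark | time |
|---|---|---|---|
| north-east | 0.80 M | the very flask that is asked about, followed so far |  |
| south-east | 0.40 M | run made earlier |  |
| flask | 0.80 M |  | 30 h |

| run | time / h | Q / % | Z / % |
|---|---|---|---|
| north-east | 0.250 | 2 | 0 |
| north-east | 0.417 | 3 | 0 |
| north-east | 0.667 | 5 | 0 |
| north-east | 1.00 | 5 | 0 |
| north-east | 1.50 | 3 | 1 |
| north-east | 2.50 | 6 | 1 |
| north-east | 4.00 | 11 | 3 |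
| south-east | 1.50 | 4 | 1 |
| south-east | 2.50 | 5 | 3 |
| south-east | 4.00 | 10 | 1 |
| south-east | 6.00 | 11 | 0 |
| south-east | 10.0 | 16 | 1 |
| south-east | 15.0 | 18 | 5 |
| south-east | 20.0 | 16 | 10 |

(each reading ± 2 percentage points)

- the earlier runs were read with a standard deviation of 2 percentage points
- steps thought possible: D -> 2 J; X + J -> E + Q; X + E -> Q + E; 2 E -> G; Q -> Z
- the reaction counts as stopped when no species that holds the X changes by six tenths of a point or more over the second half of the time

- at 30 h, what has stopped the reaction, if anything has (forward and back rates have come level / all of X has reacted / it is still moving)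
- amount of Q at 30 h, in percent of the X charged
- amount of Z at 30 h, in percent of the X charged

In the south-east run that sum stands at 26.0% at 20.0 h. Z is made at a rate proportional to Q, so Z divided by the area under the Q curve gives the constant of that step. Taking the Q readings as rising straight to 16% at 10.0 h and then running on to 16% at 20.0 h, I read the half-life of Q, the time in which a given portion of Q halves by the step to Z, as 16.6 h.

While the growing radical E stays near a steady level, X falls pseudo-first-order, with a constant that goes as the root of the D concentration. At equal loading the north-east flask holds 2.00 times the D, so its constant is 1.41 times the south-east one. Carried to 30 h, that puts 47.2% of the X reacted in the north-east flask. Fed steadily, Q there has a mean age of 15.0 h, which is 0.904 half-lives, so 53.5% of the reacted X survives as Q.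

The weak link is the steady feed: the readings of the north-east flask put 14.0% reacted by 4.00 h, more than the 6.29% a steady feed gives. So I give that portion a mean age of 28.0 h and the remaining 33.2% a mean age of 13.0 h. I commit to Q 23.7% and Z 23.5%, with the reaction still moving, since by this reckoning 52.8% of the X is unreacted and 1.81 half-lives of Q have passed.

The forecast, lower than my reckoning, gives Q 19% (12% to 27%) and Z 19% (12% to 28%), answers it is still moving, and says “the reaction has not stopped”. The flask gives: it is still moving, with Q 27.4% and Z 25.2%.

    D → 2 J (k = 0.0350 h⁻¹)
    X + J → E + Q (k = 32000 L mol⁻¹ s⁻¹)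
    X + E → Q + E, rate k3*[E]*[X] (k = 1.60 × 10⁶ L mol⁻¹ h⁻¹)
    2 E → G (k = 1.00 × 10⁸ L mol⁻¹ s⁻¹)
    Q → Z (k = 0.0390 h⁻¹)

Read at 20 h instead, all amounts held, the neighbouring flask gives Q a mean age of 10.0 h on a steady feed, which is 0.602 half-lives of 16.6 h, so the reckoning leaves 65.9% of the reacted X as Q. That neighbour holds Q 27.3% and Z 14.4%, so Q is 65.5% of its reacted X.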